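## Retrosynthetic overview

Numbering: ring A is C1(CH3 = C7)–C2–C3–C4–C5–C6 with the oxirane on C1–C6 and angelates on O–C2 and O–C3; the side chain on C4 is C8(=C14H2)–C9(OAc)–C10–C11=C12(C13)(C15).
Endgame: angelates ⇐ epoxy diol ⇐ hydroxyl-directed epoxidation of the C1=C6 cyclohexenediol; the C9 acetate is placed while the cis-2,3-diol is masked as a boronate.
Key disconnection: C1–C2 and C3–C4 together, so that C2–C3 is glyoxal inserted between a C1 alkenyl nucleophile (Z-alkenyl iodide, chromium) and a C4 allyl nucleophile (C14 allylsilane). Ring order: temporary oxane (lactol) ring, then ring A, then the oxirane.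
Enabling feature: C2 and C3 are adjacent carbinol carbons flanked by the vinylic C1 (of C1=C6) and the allylic C4 (next to the C8=C14 methylene), and the C9 oxygen lies 1,3 to C4 across C8. A glyoxal hemiacetal on O–C9 therefore puts C3 into a six-membered oxane transition-state ring (O–C2–C3–C4–C8–C9) that relays the C9 configuration to C3 and C4.
The acyclic precursor comes from three pieces in one anti-carbomagnesiation/allylation: an (S)-propargylic alcohol (C8–C13, C15), Me3SiCH2MgCl (C14) and (Z)-1-bromo-3-iodobut-2-ene (C5, C6, C1, C7).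

Key step: step 8

Remark: anhydrous monomeric glyoxal is assumed to be generated from commercial glyoxal trimer dihydrate (P2O5, heat) and used as a cold solution.

## Route

Step 1
Reactants: 1 but-2-yn-1-ol
Product: 3 (Z)-3-iodobut-2-en-1-ol, via cyclic alkenylaluminate 2 (not isolated)
Conditions: NaAlH2(OCH2CH2OCH3)2, THF, 0 °C to rt; then I2, THF, −78 °C
Reagents that add atoms: iodine (II)
Why: hydroxyl-directed trans-hydroalumination of the propargylic alcohol should place aluminium on C3 cis to the CH2O group, and iodinolysis with retention then fixes the Z iodoalkene.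

Step 2
Reactants: 3 (Z)-3-iodobut-2-en-1-ol
Product: 4 (Z)-1-bromo-3-iodobut-2-ene
Conditions: CBr4, PPh3, CH2Cl2, 0 °C
Reagents that add atoms: carbon tetrabromide (BrC(Br)(Br)Br)
Why: the Appel reaction should convert the primary allylic alcohol by SN2 displacement without allylic transposition or loss of alkene geometry.

Step 3
Reactants: 5 4-methylpent-3-enoic acid
Product: 7 N-methoxy-N,4-dimethylpent-3-enamide, via acylimidazole 6 (not isolated)
Conditions: 1,1′-carbonyldiimidazole, CH2Cl2, rt; then MeNH(OMe)·HCl, rt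
Reagents that add atoms: N,O-dimethylhydroxylamine hydrochloride (CNOC.Cl)
Why: amide formation through the acylimidazole runs under near-neutral conditions, so the β,γ-double bond should not move into conjugation.

Step 4
Reactants: 7 N-methoxy-N,4-dimethylpent-3-enamide; 8 ethynyl(trimethyl)silane
Product: 9 6-methyl-1-(trimethylsilyl)hept-5-en-1-yn-3-one
Conditions: 8, n-BuLi, THF, −78 °C; then 7, −78 to 0 °C; aq. NH4Cl
Reagents that add atoms: none
Why: in the Weinreb ketone synthesis the chelated tetrahedral intermediate should prevent over-addition, and the weakly basic acetylide at low temperature should not enolise the skipped system.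

Step 5
Reactants: 9 6-methyl-1-(trimethylsilyl)hept-5-en-1-yn-3-one
Product: 10 (3S)-6-methyl-1-(trimethylsilyl)hept-5-en-1-yn-3-ol
Conditions: Ru[(S,S)-TsNCH(Ph)CH(Ph)NH](p-cymene) (1 mol %), 2-propanol, rt
Reagents that add atoms: none
Why: in the Noyori asymmetric transfer hydrogenation of alkynyl ketones the alkynyl group takes the place of the aryl group of the usual model, so the (S,S) catalyst should give the (S) carbinol (this sets C9), and the base-free conditions should leave the skipped enone unconjugated.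

Step 6
Reactants: 10 (3S)-6-methyl-1-(trimethylsilyl)hept-5-en-1-yn-3-ol
Product: 11 (3S)-6-methylhept-5-en-1-yn-3-ol
Conditions: K2CO3 (0.2 equiv), MeOH, rt
Reagents that add atoms: none
Why: base-catalysed methanolysis should cleave the alkynyl C–Si bond without touching the stereocentre.

Step 7
Reactants: 11 (3S)-6-methylhept-5-en-1-yn-3-ol; 12 [(trimethylsilyl)methyl]magnesium chloride; 4 (Z)-1-bromo-3-iodobut-2-ene
Product: 14 (5S,6E,9Z)-10-iodo-2-methyl-6-[(trimethylsilyl)methyl]undeca-2,6,9-trien-5-ol, via cyclic alkenylmagnesium alkoxide 13 (not isolated)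
Conditions: 12 (3 equiv), CuI (10 mol %), THF–Et2O, 0 °C to rt; then 4 (2 equiv), −30 to 0 °C; aq. NH4Cl
Reagents that add atoms: none
Why: in the copper-catalysed anti-carbomagnesiation of the propargylic alkoxide the CH2SiMe3 group should add to the proximal alkyne carbon C8 and magnesium to C4 inside a five-membered chelate cis to C9; SN2 allylation at the primary bromide of 4 with retention then places C5 cis to C9 (E allylsilane) and leaves the alkenyl iodide untouched.

Step 8
Reactants: 14 (5S,6E,9Z)-10-iodo-2-methyl-6-[(trimethylsilyl)methyl]undeca-2,6,9-trien-5-ol; 15 glyoxal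
Product: 19 (1R,2S,6S)-6-[(3S)-3-hydroxy-6-methylhepta-1,5-dien-2-yl]-3-methylcyclohex-3-ene-1,2-diol, via glyoxal hemiacetal 16 (not isolated), via methylidene lactol 17 (not isolated), via open-chain hydroxy aldehyde 18 (not isolated)
Conditions: 15 (1.2 equiv), MeCN–CH2Cl2, −40 °C; then Sc(OTf)3 (10 mol %), −40 to 0 °C; then DMSO, CrCl2 (8 equiv), NiCl2 (2 mol %), rt
Reagents that add atoms: none
Why: Proposed new method: the C9 hydroxyl of 14 should add to glyoxal to give hemiacetal 16, whose remaining aldehyde (C3), activated by Sc(OTf)3, is attacked by C4 of the (E)-allylsilane in an anti-SE2′ Hosomi–Sakurai cyclisation (six-membered oxane ring, exo at the carbonyl and endo at the allylsilane π bond) that forms C3–C4 and the C8=C14 methylene; lactol 17 is in equilibrium with hydroxy aldehyde 18, and after addition of CrCl2/NiCl2 the alkenylchromium (trivalent chromium) made from the (Z)-iodide adds to the C2 aldehyde (Nozaki–Hiyama–Kishi reaction, 6-exo-trig) to form C1–C2 and ring A. The closest known reaction types are Lewis acid-promoted intramolecular allylsilane–aldehyde cyclisations to methylenecycloalkanols, temporary hemiacetal tethers, and intramolecular Nozaki–Hiyama–Kishi closures of 2-cyclohexenols; their merger in one flask on free glyoxal is not known. C4 is set by the chair-like transition state of the tethered addition: the C5 chain, being cis to C9 on the alkene, is forced axial, so the C10 chain on C9 must be equatorial to avoid a 1,3-diaxial clash, and the (9S) centre thereby fixes (4S). C3 is set by the synclinal approach of the complexed carbonyl (oxygen axial, anti to the axial C5 chain), which gives (3R), that is, C3–O cis to the C4 side chain in ring A. C2 is set in the chromium step, where the tethered alkenyl group can only reach the aldehyde chelated to the C3 oxygen from the C4 side, which should give the cis-2,3-diol (2S). The step needs tethered rather than untethered addition (secured by preforming 16 with near-stoichiometric glyoxal and by the six-membered transition state), E geometry at C8=C4 (from step 7) and Z geometry at C1=C6 with iodine cis to C5 so that the ring alkene can close (from steps 1 and 2).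

Step 9
Reactants: 19 (1R,2S,6S)-6-[(3S)-3-hydroxy-6-methylhepta-1,5-dien-2-yl]-3-methylcyclohex-3-ene-1,2-diol
Product: 22 (3S)-2-[(1S,5S,6R)-5,6-dihydroxy-4-methylcyclohex-3-en-1-yl]-6-methylhepta-1,5-dien-3-yl acetate, via cyclic phenylboronate 20 (not isolated), via boronate acetate 21 (not isolated)
Conditions: PhB(OH)2 (1.05 equiv), CH2Cl2, rt; then Ac2O, pyridine, DMAP (5 mol %), 0 °C to rt; then aqueous sorbitol–Na2CO3 wash
Reagents that add atoms: acetic anhydride (CC(=O)OC(C)=O)
Why: transient boronate masking should tie up the cis-2,3-diol as a five-membered phenylboronate so that only the C9 hydroxyl is acetylated, and hydrolytic work-up then returns the diol.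

Step 10
Reactants: 22 (3S)-2-[(1S,5S,6R)-5,6-dihydroxy-4-methylcyclohex-3-en-1-yl]-6-methylhepta-1,5-dien-3-yl acetate
Product: 23 (3S)-2-[(1R,2R,3R,4S,6S)-2,3-dihydroxy-1-methyl-7-oxabicyclo[4.1.0]heptan-4-yl]-6-methylhepta-1,5-dien-3-yl acetate
Conditions: VO(acac)2 (5 mol %), t-BuOOH (1.3 equiv), CH2Cl2, 0 °C to rt
Reagents that add atoms: tert-butyl hydroperoxide (CC(C)(C)OO)
Why: the vanadium-catalysed, hydroxyl-directed epoxidation should deliver oxygen to the trisubstituted C1=C6 alkene syn to the allylic C2 hydroxyl (setting C1 and C6, oxirane cis to both hydroxyls), while the side-chain alkenes, which have no free allylic hydroxyl, should react much more slowly.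

Step 11
Reactants: 23 (3S)-2-[(1R,2R,3R,4S,6S)-2,3-dihydroxy-1-methyl-7-oxabicyclo[4.1.0]heptan-4-yl]-6-methylhepta-1,5-dien-3-yl acetate; 24 angelic acid
Product: 25 (1S,2R,3R,4S,6S)-4-[(3S)-3-(acetyloxy)-6-methylhepta-1,5-dien-2-yl]-1-methyl-7-oxabicyclo[4.1.0]heptane-2,3-diyl bis[(2Z)-2-methylbut-2-enoate]
Conditions: 24 (6 equiv), 2,4,6-trichlorobenzoyl chloride, Et3N, toluene, rt; then 23, toluene, 80 °C
Reagents that add atoms: none
Why: Yamaguchi-type mixed-anhydride acylation without a nucleophilic catalyst should transfer the angeloyl group to both secondary hydroxyls with the Z geometry intact, and the base-buffered medium should spare the oxirane.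

## Compound list

1 | but-2-yn-1-ol | CC#CCO | starting material
2 | sodium cyclic alkenylaluminate (aluminium on C3, bound to the alkoxide oxygen and two 2-methoxyethoxy groups) | CC1=CCO[Al-]1(OCCOC)OCCOC.[Na+] | intermediate
3 | (Z)-3-iodobut-2-en-1-ol | C/C(I)=C/CO | intermediate
4 | (Z)-1-bromo-3-iodobut-2-ene | C/C(I)=C/CBr | intermediate
5 | 4-methylpent-3-enoic acid | CC(C)=CCC(=O)O | starting material
6 | 1-(4-methylpent-3-enoyl)-1H-imidazole | CC(C)=CCC(=O)n1ccnc1 | intermediate
7 | N-methoxy-N,4-dimethylpent-3-enamide | CON(C)C(=O)CC=C(C)C | intermediate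
8 | ethynyl(trimethyl)silane | C#C[Si](C)(C)C | starting material
9 | 6-methyl-1-(trimethylsilyl)hept-5-en-1-yn-3-one | C[Si](C)(C)C#CC(=O)CC=C(C)C | intermediate
10 | (3S)-6-methyl-1-(trimethylsilyl)hept-5-en-1-yn-3-ol | C[Si](C)(C)C#C[C@@H](O)CC=C(C)C | intermediate
11 | (3S)-6-methylhept-5-en-1-yn-3-ol | C#C[C@@H](O)CC=C(C)C | intermediate
12 | [(trimethylsilyl)methyl]magnesium chloride | C[Si](C)(C)C[Mg]Cl | starting material
13 | cyclic alkenylmagnesium alkoxide (magnesium on C4, cis to C9, chelated by the C9 oxygen) | C[Si](C)(C)CC1=C[Mg]O[C@H]1CC=C(C)C | intermediate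
14 | (5S,6E,9Z)-10-iodo-2-methyl-6-[(trimethylsilyl)methyl]undeca-2,6,9-trien-5-ol | C[Si](C)(C)C/C(=C/C/C=C(/C)I)[C@@H](O)CC=C(C)C | intermediate
15 | glyoxal (ethanedial) | O=CC=O | starting material
16 | 2-hydroxy-2-{[(5S,6E,9Z)-10-iodo-2-methyl-6-[(trimethylsilyl)methyl]undeca-2,6,9-trien-5-yl]oxy}acetaldehyde (both hemiacetal epimers) | C[Si](C)(C)C/C(=C/C/C=C(/C)I)[C@H](CC=C(C)C)OC(O)C=O | intermediate
17 | (3R,4S,6S)-4-[(2Z)-3-iodobut-2-en-1-yl]-5-methylidene-6-(3-methylbut-2-en-1-yl)oxane-2,3-diol (both anomers) | OC1O[C@@H](CC=C(C)C)C(=C)[C@H](C/C=C(/C)I)[C@H]1O | intermediate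
18 | (2R,3S,5S)-2,5-dihydroxy-3-[(2Z)-3-iodobut-2-en-1-yl]-8-methyl-4-methylidenenon-7-enal | O=C[C@H](O)[C@@H](C/C=C(/C)I)C(=C)[C@@H](O)CC=C(C)C | intermediate
19 | (1R,2S,6S)-6-[(3S)-3-hydroxy-6-methylhepta-1,5-dien-2-yl]-3-methylcyclohex-3-ene-1,2-diol (C2–OH, C3–OH and the C4 side chain all cis) | C=C([C@H](CC=C(C)C)O)[C@@H]1CC=C(C)[C@H](O)[C@@H]1O | intermediate
20 | cyclic phenylboronate of the C2,C3-diol of 19 (C9 hydroxyl free) | C=C([C@H](CC=C(C)C)O)[C@@H]1CC=C(C)[C@@H]2OB(c3ccccc3)O[C@H]12 | intermediate
21 | C9 acetate of boronate 20 | C=C([C@H](CC=C(C)C)OC(C)=O)[C@@H]1CC=C(C)[C@@H]2OB(c3ccccc3)O[C@H]12 | intermediate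
22 | (3S)-2-[(1S,5S,6R)-5,6-dihydroxy-4-methylcyclohex-3-en-1-yl]-6-methylhepta-1,5-dien-3-yl acetate | C=C([C@H](CC=C(C)C)OC(C)=O)[C@@H]1CC=C(C)[C@H](O)[C@@H]1O | intermediate
23 | (3S)-2-[(1R,2R,3R,4S,6S)-2,3-dihydroxy-1-methyl-7-oxabicyclo[4.1.0]heptan-4-yl]-6-methylhepta-1,5-dien-3-yl acetate (oxirane, both hydroxyls and the side chain all cis) | C=C([C@H](CC=C(C)C)OC(C)=O)[C@@H]1C[C@@H]2O[C@]2(C)[C@H](O)[C@@H]1O | intermediate
24 | angelic acid, (2Z)-2-methylbut-2-enoic acid | C/C=C(/C)C(=O)O | starting material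
25 | (1S,2R,3R,4S,6S)-4-[(3S)-3-(acetyloxy)-6-methylhepta-1,5-dien-2-yl]-1-methyl-7-oxabicyclo[4.1.0]heptane-2,3-diyl bis[(2Z)-2-methylbut-2-enoate] | C=C([C@H](CC=C(C)C)OC(C)=O)[C@@H]1C[C@@H]2O[C@]2(C)[C@H](OC(=O)/C(C)=C\C)[C@@H]1OC(=O)/C(C)=C\C | target

## Step count and risks

Total step count: 11. Longest linear sequence: 9 steps (steps 3 to 11); steps 1 and 2 make the second fragment.

Steps most likely to fail:

1. Step 8 (proposed new method). The hemiacetal tether may form incompletely, so that untethered addition to free glyoxal with poor facial selectivity at C4, and oligomerisation of glyoxal, compete. The fallback uses a covalent ester tether and known reactions only, sets out from 14 and comes back at 19. Esterification of 14 with 2-[(tert-butyldimethylsilyl)oxy]acetic acid (DCC, DMAP, CH2Cl2) should give the silyloxyacetate F1. Desilylation (n-Bu4NF, AcOH, THF) should give the glycolate F2, and Dess–Martin oxidation the glyoxylate F3. BF3·OEt2 (CH2Cl2, −78 °C) should then close the hydroxy lactone F4 by the same chair-like Hosomi–Sakurai transition state. Reduction with i-Bu2AlH (CH2Cl2, −78 °C) should give lactol 17, now isolated, and CrCl2/NiCl2 in DMSO should convert it into 19.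

2. Step 7. The excess Grignard reagent or the alkenylmagnesium intermediate may couple at the alkenyl iodide of 4, or attack 4 in the SN2′ sense, which would erode the yield of the one-flask three-component union. The fallback builds the iodoalkene by olefination instead, sets out from 11 (through 13) and comes back at 14. Intermediate 13 is trapped with ethylene oxide (−30 to 0 °C) to give the diol F5. TEMPO/PhI(OAc)2 should oxidise and lactonise it to the dihydropyranone F6, and i-Bu2AlH (−78 °C) should give the lactol F7. Stork–Zhao olefination with Ph3P=C(I)CH3 (from (1-iodoethyl)triphenylphosphonium iodide and NaN(SiMe3)2, THF, −78 °C) should then give the Z iodoalkene 14.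

3. Step 11. The angeloyl group may isomerise to the E (tigloyl) isomer during acyl transfer, and acylation of the hindered C2 hydroxyl next to the oxirane may be incomplete. The fallback builds the Z enoates on the molecule, sets out from 23 and comes back at 25. Esterification of both hydroxyls with 2-[bis(2,2,2-trifluoroethoxy)phosphoryl]propanoic acid (DCC, DMAP) should give the bis(phosphonate) F8. Still–Gennari olefination with acetaldehyde (KN(SiMe3)2, 18-crown-6, THF, −78 °C) should then give both (Z)-2-methylbut-2-enoates of 25.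

Further compounds

F1 | step 8 | (5S,6E,9Z)-10-iodo-2-methyl-6-[(trimethylsilyl)methyl]undeca-2,6,9-trien-5-yl 2-[(tert-butyldimethylsilyl)oxy]acetate | C[Si](C)(C)C/C(=C/C/C=C(/C)I)[C@H](CC=C(C)C)OC(=O)CO[Si](C)(C)C(C)(C)C
F2 | step 8 | (5S,6E,9Z)-10-iodo-2-methyl-6-[(trimethylsilyl)methyl]undeca-2,6,9-trien-5-yl 2-hydroxyacetate | C[Si](C)(C)C/C(=C/C/C=C(/C)I)[C@H](CC=C(C)C)OC(=O)CO
F3 | step 8 | (5S,6E,9Z)-10-iodo-2-methyl-6-[(trimethylsilyl)methyl]undeca-2,6,9-trien-5-yl 2-oxoacetate | C[Si](C)(C)C/C(=C/C/C=C(/C)I)[C@H](CC=C(C)C)OC(=O)C=O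
F4 | step 8 | (3R,4S,6S)-3-hydroxy-4-[(2Z)-3-iodobut-2-en-1-yl]-5-methylidene-6-(3-methylbut-2-en-1-yl)oxan-2-one | O=C1O[C@@H](CC=C(C)C)C(=C)[C@H](C/C=C(/C)I)[C@H]1O
F5 | step 7 | (3E,5S)-8-methyl-4-[(trimethylsilyl)methyl]nona-3,7-diene-1,5-diol | C[Si](C)(C)C/C(=C/CCO)[C@@H](O)CC=C(C)C
F6 | step 7 | (6S)-6-(3-methylbut-2-en-1-yl)-5-[(trimethylsilyl)methyl]-3,6-dihydro-2H-pyran-2-one | O=C1CC=C(C[Si](C)(C)C)[C@H](CC=C(C)C)O1
F7 | step 7 | (6S)-6-(3-methylbut-2-en-1-yl)-5-[(trimethylsilyl)methyl]-3,6-dihydro-2H-pyran-2-ol (both anomers) | OC1CC=C(C[Si](C)(C)C)[C@H](CC=C(C)C)O1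
F8 | step 11 | (1S,2R,3R,4S,6S)-4-[(3S)-3-(acetyloxy)-6-methylhepta-1,5-dien-2-yl]-1-methyl-7-oxabicyclo[4.1.0]heptane-2,3-diyl bis{2-[bis(2,2,2-trifluoroethoxy)phosphoryl]propanoate} | C=C([C@H](CC=C(C)C)OC(C)=O)[C@@H]1C[C@@H]2O[C@]2(C)[C@H](OC(=O)C(C)P(=O)(OCC(F)(F)F)OCC(F)(F)F)[C@@H]1OC(=O)C(C)P(=O)(OCC(F)(F)F)OCC(F)(F)F
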